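The flavonol is disconnected at the C4 carbonyl of ring C: C4 is treated as carbon monoxide inserted between C4a of ring A and the C3–C2 alkyne carbons that carry ring B, while O1–C2 arises from a ring A phenol adding to the resulting ynone. A single palladium-catalysed carbonylative coupling–cyclisation should therefore join mirror-symmetric 2-iodo-5-methoxyresorcinol, CO and 4-benzyloxy-3-methoxyphenylacetylene into the complete 5-hydroxy-7-methoxyflavone; since the two hydroxyls flanking the iodide are equivalent, ring A regiochemistry cannot go astray. The C3 oxygen, the sulfate and the free phenols follow by routine functional-group steps.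

Key step: step 5

Assumption: the target is taken as the free hydrogen sulfate as drawn; because enol hydrogen sulfates are acid-labile, the sulfate is carried as its triethylammonium salt and protonated only in the last operation by cold cation exchange. O-Benzylvanillin 6 is taken as a catalogue compound.

Step 1
Reactants: 1 5-methoxyresorcinol
Product: 2 1-methoxy-3,5-bis(methoxymethoxy)benzene
Conditions: MOMCl, i-Pr2NEt, CH2Cl2, 0 °C to rt
Reagents that add atoms: chloromethyl methyl ether, COCCl
Why: Williamson-type O-alkylation of both phenols by the reactive α-chloro ether under amine base should be fast, leaves the methyl ether untouched and installs the two acetal groups that direct the metalation in step 2.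

Step 2
Reactants: 2 1-methoxy-3,5-bis(methoxymethoxy)benzene
Product: 4 2-iodo-5-methoxy-1,3-bis(methoxymethoxy)benzene, via aryllithium 3 (not isolated)
Conditions: n-BuLi, THF, 0 °C; then I2, THF, −78 °C to rt
Reagents that add atoms: iodine, II
Why: Directed ortho-metalation should remove the ring hydrogen flanked by the two chelating methoxymethyl ethers in preference to those next to the weaker methoxy director, and iodine traps the aryllithium at that carbon.

Step 3
Reactants: 4 2-iodo-5-methoxy-1,3-bis(methoxymethoxy)benzene
Product: 5 2-iodo-5-methoxybenzene-1,3-diol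
Conditions: HCl (1.25 M in MeOH), 0 °C to rt, dark
Reagents that add atoms: none
Why: Acid-catalysed transacetalisation to methanol should cleave both methoxymethyl ethers under mild conditions, with low temperature, short contact time and exclusion of light chosen to keep the electron-rich aryl iodide intact.

Step 4
Reactants: 6 4-(benzyloxy)-3-methoxybenzaldehyde
Product: 7 1-(benzyloxy)-4-ethynyl-2-methoxybenzene
Conditions: dimethyl (1-diazo-2-oxopropyl)phosphonate, K2CO3, MeOH, rt
Reagents that add atoms: dimethyl (1-diazo-2-oxopropyl)phosphonate, COP(=O)(OC)C(=[N+]=[N-])C(C)=O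
Why: Ohira–Bestmann (Seyferth–Gilbert) one-carbon homologation of the non-enolisable aryl aldehyde by the diazomethylphosphonate anion released in situ should give the terminal alkyne under carbonate/methanol conditions that the benzyl ether tolerates.

Step 5
Reactants: 5 2-iodo-5-methoxybenzene-1,3-diol; 7 1-(benzyloxy)-4-ethynyl-2-methoxybenzene; 8 carbon monoxide
Product: 11 2-[4-(benzyloxy)-3-methoxyphenyl]-5-hydroxy-7-methoxy-4H-chromen-4-one, via ynone 9 (not isolated), via enaminone 10 (not isolated)
Conditions: PdCl2(dppf) (5 mol%), CO (20 bar), Et2NH, 120 °C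
Reagents that add atoms: none
Why: Zerovalent palladium formed from PdCl2(dppf) should insert into the C–I bond of 5, CO then inserts to give an aroylpalladium species, and transfer of the amine-deprotonated alkyne followed by reductive elimination forms C4a–C4 and C4–C3 in ynone 9. Diethylamine adds reversibly to 9 to give enaminone 10, and one of the two equivalent ortho hydroxyls then displaces the amine at C2 by 6-endo addition–elimination (6-endo-dig with respect to the ynone), forming O1–C2 and closing ring C. The closest known reaction type is the palladium-catalysed carbonylative Sonogashira annulation of ortho-iodophenols with terminal arylalkynes to flavones, applied here to a doubly ortho-oxygenated iodide. No stereocentre is created. The step needs carbonylative over direct alkynylation, which CO pressure and the absence of copper secure, and six-membered flavone over five-membered aurone closure, which the secondary-amine pathway through 10 secures. Ring A regiochemistry is settled by the mirror symmetry of 5, the unused hydroxyl becoming the chelated 5-OH.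

Step 6
Reactants: 11 2-[4-(benzyloxy)-3-methoxyphenyl]-5-hydroxy-7-methoxy-4H-chromen-4-one
Product: 12 5-(benzyloxy)-2-[4-(benzyloxy)-3-methoxyphenyl]-7-methoxy-4H-chromen-4-one
Conditions: BnBr, K2CO3, n-Bu4NI (cat.), DMF, 70 °C
Reagents that add atoms: benzyl bromide, BrCc1ccccc1
Why: Williamson etherification in hot DMF should overcome the hydrogen bond of the 5-hydroxyl to the C4 carbonyl, so that no free phenol meets the oxidant of step 7 and both phenol protecting groups can leave together at the end.

Step 7
Reactants: 12 5-(benzyloxy)-2-[4-(benzyloxy)-3-methoxyphenyl]-7-methoxy-4H-chromen-4-one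
Product: 14 5-(benzyloxy)-2-[4-(benzyloxy)-3-methoxyphenyl]-3-hydroxy-7-methoxy-4H-chromen-4-one, via flavone epoxide 13 (not isolated)
Conditions: dimethyldioxirane (acetone solution), CH2Cl2, 0 °C to rt; then p-TsOH·H2O (cat.), CH2Cl2, rt
Reagents that add atoms: dimethyldioxirane, CC1(C)OO1
Why: Electrophilic epoxidation of the C2–C3 enol-ether double bond by neutral dimethyldioxirane should give the racemic, necessarily cis-fused epoxide, which under acid opens at C2 to the oxygen-stabilised benzylic cation and loses the C3 proton to give the aromatic 3-hydroxyflavone, erasing both transient stereocentres (epoxidation–isomerisation route to flavonols).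

Step 8
Reactants: 14 5-(benzyloxy)-2-[4-(benzyloxy)-3-methoxyphenyl]-3-hydroxy-7-methoxy-4H-chromen-4-one
Product: 15 triethylammonium 5-(benzyloxy)-2-[4-(benzyloxy)-3-methoxyphenyl]-7-methoxy-4-oxo-4H-chromen-3-yl sulfate
Conditions: SO3·NEt3, Et3N, DMF, 60 °C
Reagents that add atoms: sulfur trioxide–triethylamine complex, CC[N+](CC)(CC)S(=O)(=O)[O-]
Why: O-Sulfation of the only free hydroxyl, the acidic enolic 3-OH, by the amine–sulfur trioxide complex should give the sulfate monoester directly as its chromatographable triethylammonium salt, the standard method for flavonol sulfates.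

Step 9
Reactants: 15 triethylammonium 5-(benzyloxy)-2-[4-(benzyloxy)-3-methoxyphenyl]-7-methoxy-4-oxo-4H-chromen-3-yl sulfate
Product: 17 rhamnazin 3-O-sulfate, via triethylammonium salt 16 (not isolated)
Conditions: H2 (1 atm), Pd/C, MeOH/THF, rt; then Dowex 50WX8 (H+ form), MeOH/H2O, 0 °C, freeze-dry
Reagents that add atoms: none
Why: Catalytic hydrogenolysis should cleave both benzyl aryl ethers under neutral conditions that the sulfate monoester and the conjugated flavonol tolerate, and brief cold contact with a sulfonic acid resin exchanges triethylammonium for a proton to deliver the hydrogen sulfate as drawn.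

Compound list
1 | 5-methoxyresorcinol (5-methoxybenzene-1,3-diol) | COc1cc(O)cc(O)c1 | starting material
2 | 1-methoxy-3,5-bis(methoxymethoxy)benzene | COCOc1cc(OC)cc(OCOC)c1 | intermediate
3 | [4-methoxy-2,6-bis(methoxymethoxy)phenyl]lithium | [Li]c1c(OCOC)cc(OC)cc1OCOC | intermediate
4 | 2-iodo-5-methoxy-1,3-bis(methoxymethoxy)benzene | COCOc1cc(OC)cc(OCOC)c1I | intermediate
5 | 2-iodo-5-methoxybenzene-1,3-diol | COc1cc(O)c(I)c(O)c1 | intermediate
6 | 4-(benzyloxy)-3-methoxybenzaldehyde (O-benzylvanillin) | COc1cc(C=O)ccc1OCc1ccccc1 | starting material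
7 | 1-(benzyloxy)-4-ethynyl-2-methoxybenzene | C#Cc1ccc(OCc2ccccc2)c(OC)c1 | intermediate
8 | carbon monoxide | [C-]#[O+] | starting material
9 | 3-[4-(benzyloxy)-3-methoxyphenyl]-1-(2,6-dihydroxy-4-methoxyphenyl)prop-2-yn-1-one | COc1cc(O)c(C(=O)C#Cc2ccc(OCc3ccccc3)c(OC)c2)c(O)c1 | intermediate
10 | (E)-3-[4-(benzyloxy)-3-methoxyphenyl]-3-(diethylamino)-1-(2,6-dihydroxy-4-methoxyphenyl)prop-2-en-1-one (geometry immaterial to the closure) | CCN(CC)/C(=C/C(=O)c1c(O)cc(OC)cc1O)c1ccc(OCc2ccccc2)c(OC)c1 | intermediate
11 | 2-[4-(benzyloxy)-3-methoxyphenyl]-5-hydroxy-7-methoxy-4H-chromen-4-one | COc1cc(O)c2c(=O)cc(-c3ccc(OCc4ccccc4)c(OC)c3)oc2c1 | intermediate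
12 | 5-(benzyloxy)-2-[4-(benzyloxy)-3-methoxyphenyl]-7-methoxy-4H-chromen-4-one | COc1cc(OCc2ccccc2)c2c(=O)cc(-c3ccc(OCc4ccccc4)c(OC)c3)oc2c1 | intermediate
13 | racemic 2,3-epoxide of 12 (2,3-epoxyflavanone, oxirane cis-fused across C2–C3 of ring C; one enantiomer drawn) | O=C1[C@@H]2O[C@]2(c2ccc(OCc3ccccc3)c(OC)c2)Oc2cc(OC)cc(OCc3ccccc3)c21 | intermediate
14 | 5-(benzyloxy)-2-[4-(benzyloxy)-3-methoxyphenyl]-3-hydroxy-7-methoxy-4H-chromen-4-one | COc1cc(OCc2ccccc2)c2c(=O)c(O)c(-c3ccc(OCc4ccccc4)c(OC)c3)oc2c1 | intermediate
15 | triethylammonium 5-(benzyloxy)-2-[4-(benzyloxy)-3-methoxyphenyl]-7-methoxy-4-oxo-4H-chromen-3-yl sulfate | COc1cc(OCc2ccccc2)c2c(=O)c(OS(=O)(=O)[O-])c(-c3ccc(OCc4ccccc4)c(OC)c3)oc2c1.CC[NH+](CC)CC | intermediate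
16 | triethylammonium 5-hydroxy-2-(4-hydroxy-3-methoxyphenyl)-7-methoxy-4-oxo-4H-chromen-3-yl sulfate | COc1cc(O)c2c(=O)c(OS(=O)(=O)[O-])c(-c3ccc(O)c(OC)c3)oc2c1.CC[NH+](CC)CC | intermediate
17 | rhamnazin 3-O-sulfate (5-hydroxy-2-(4-hydroxy-3-methoxyphenyl)-7-methoxy-4-oxo-4H-chromen-3-yl hydrogen sulfate) | COc1cc(O)c2c(=O)c(OS(=O)(=O)O)c(-c3ccc(O)c(OC)c3)oc2c1 | target

Total step count: 9. Longest linear sequence: 8 steps (steps 1–3 and 5–9); step 4 is the one-step branch to the alkyne.

Steps most likely to fail

Step 5. Oxidative addition at the doubly ortho-substituted, electron-rich iodide may be slow enough for hydrodeiodination to compete. Direct alkynylation without CO uptake (leading on to a benzofuran), capture of the aroylpalladium species by diethylamine, or five-membered closure could also divert material. The fallback builds the same ynone without palladium, setting out from aryllithium 3 and alkyne 7 and returning at 11. Aryllithium 3 (made as in step 2) is quenched with DMF to give 4-methoxy-2,6-bis(methoxymethoxy)benzaldehyde F1. Alkyne 7 is deprotonated with n-BuLi in THF at −78 °C to lithium [4-(benzyloxy)-3-methoxyphenyl]acetylide F2, which adds to F1 to give the racemic propargylic alcohol F3. Oxidation with manganese dioxide (MnO2) in CH2Cl2 gives the bis-acetal ynone F4. Methanolic HCl then removes both acetals to release ynone 9, now with no aryl iodide present to suffer, and warming 9 with Et2NH in DMF closes ring C through enaminone 10 to flavone 11.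

Step 7. The dioxirane may attack the electron-rich alkoxyarenes or the benzylic C–H bonds, epoxidation of the hindered enone may stall, or the epoxide may open by hydration or ring contraction instead of enolisation. The fallback runs from 12 to 14 by C3 metalation and oxidation. LiN(i-Pr)2 in THF at −78 °C should remove the C3 hydrogen of 12 to give the 3-lithioflavone F5. Trapping with B(OMe)3 gives the dimethyl flavon-3-ylboronate F6, and oxidation of the C–B bond with H2O2/AcOH delivers 3-hydroxyflavone 14.

Step 3. Under the acid needed for acetal cleavage, the iodine of the phloroglucinol-type ring may migrate to C4 or be lost by ipso-protonation. The fallback avoids acid and the protecting groups altogether, going from 1 directly to 5. Iodination of 5-methoxyresorcinol 1 with I2 and NaHCO3 in water/THF at 0 °C should place iodine kinetically between the two hydroxyls of the phenoxide. The symmetric substitution pattern of 5 would have to be confirmed before use. This fallback makes no compound outside the list (F0).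

Further compounds
F1 | step 5 | 4-methoxy-2,6-bis(methoxymethoxy)benzaldehyde | COCOc1cc(OC)cc(OCOC)c1C=O
F2 | step 5 | lithium [4-(benzyloxy)-3-methoxyphenyl]acetylide | [Li]C#Cc1ccc(OCc2ccccc2)c(OC)c1
F3 | step 5 | racemic 3-[4-(benzyloxy)-3-methoxyphenyl]-1-[4-methoxy-2,6-bis(methoxymethoxy)phenyl]prop-2-yn-1-ol | COCOc1cc(OC)cc(OCOC)c1C(O)C#Cc1ccc(OCc2ccccc2)c(OC)c1
F4 | step 5 | 3-[4-(benzyloxy)-3-methoxyphenyl]-1-[4-methoxy-2,6-bis(methoxymethoxy)phenyl]prop-2-yn-1-one | COCOc1cc(OC)cc(OCOC)c1C(=O)C#Cc1ccc(OCc2ccccc2)c(OC)c1
F5 | step 7 | {5-(benzyloxy)-2-[4-(benzyloxy)-3-methoxyphenyl]-7-methoxy-4-oxo-4H-chromen-3-yl}lithium | [Li]c1c(-c2ccc(OCc3ccccc3)c(OC)c2)oc2cc(OC)cc(OCc3ccccc3)c2c1=O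
F6 | step 7 | dimethyl {5-(benzyloxy)-2-[4-(benzyloxy)-3-methoxyphenyl]-7-methoxy-4-oxo-4H-chromen-3-yl}boronate | COB(OC)c1c(-c2ccc(OCc3ccccc3)c(OC)c2)oc2cc(OC)cc(OCc3ccccc3)c2c1=O
F0 | step 3 | none | none
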